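**Plan**
1. The target is 3-henicosyl-2,5-dihydroxy-6-methyl-1,4-benzoquinone. Retrosynthesis first masks the two acidic OH groups as O-ethyl and O-isopropyl vinylogous esters (15) and steps back to the hydroquinone level.
2. The ring bond between the carbonyl carbon next to the henicosyl-bearing carbon and the ethoxy-bearing carbon is cut, and that carbonyl carbon is re-joined to the para carbonyl carbon. This contracts the six-membered ring to a 4-alkenyl-4-hydroxycyclobutenone (11).
3. Next cuts: the carbinol–alkenyl C–C bond (cyclobutenedione 6 + β-ethoxyvinyllithium 10), then the ring–henicosyl C–C bond (diisopropyl squarate + a C21 Grignard reagent from docosanoic acid).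
4. Enabling feature: in the quinone ring each of the two para C=O carbons is flanked by one alkyl-bearing and one oxygen-bearing sp2 carbon. The four contiguous atoms C(=O)–C(C21)–C(O)–C(=O) map onto a squarate-derived four-membered ring, and the remaining C(CH3)=C(O) pair onto an enol ether double bond.
5. Forward: the chain is joined to the squarate (step 2), the enol ether unit is added (step 4), and the only ring of the target arises in step 5 by four- to six-membered ring expansion and oxidation. The ethers are hydrolysed last.
6. Stereochemistry: the target has none. The Z geometry of 9 only keeps the vinyllithium stable, and the racemic carbinol centre of 11 vanishes in step 5.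

Key step: step 5

Remark: the target is achiral and is drawn as one tautomer of a 2,5-dihydroxy-1,4-benzoquinone; the route is planned for this tautomeric system, and 1-bromohenicosane is made from the abundant C22 acid and not assumed to be purchasable.

**Step 1**
Reactants: 1 docosanoic acid
Product: 2 1-bromohenicosane
Conditions: HgO (red), Br2, CCl4, reflux, dark
Reagents that add atoms: bromine, BrBr
Why: Hunsdiecker bromodecarboxylation in the Cristol–Firth form, a radical-chain loss of CO2 that is well behaved for long straight-chain fatty acids and should give the odd-carbon primary bromide from the even-carbon acid.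

**Step 2**
Reactants: 2 1-bromohenicosane; 3 3,4-di(propan-2-yloxy)cyclobut-3-ene-1,2-dione (diisopropyl squarate)
Product: 6 3-henicosyl-4-(propan-2-yloxy)cyclobut-3-ene-1,2-dione, via henicosylmagnesium bromide 4 (not isolated), via hydroxycyclobutenone adduct 5 (not isolated)
Conditions: Mg, THF, 50 °C; then 3, THF, −78 to −40 °C; NH4Cl aq; crude 5, conc. HCl (cat.), CH2Cl2, rt
Reagents that add atoms: water, O (from the aqueous HCl; it supplies the new carbonyl oxygen)
Why: Grignard 1,2-addition to one squarate carbonyl should stop at mono-addition because the remaining carbonyl of 5 is a deactivated vinylogous ester, and acid-catalysed allylic transposition with loss of propan-2-ol then gives the 3-alkyl-4-alkoxycyclobutenedione (the standard squarate alkylation sequence); the racemic carbinol centre of 5 is lost at once.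

**Step 3**
Reactants: 7 1-ethoxyprop-1-ene (commercial cis/trans mixture)
Product: 9 (Z)-2-bromo-1-ethoxyprop-1-ene, via 1,2-dibromo-1-ethoxypropane 8 (not isolated)
Conditions: Br2, CH2Cl2, −78 °C; then iPr2NEt, −78 °C to reflux; fractional distillation
Reagents that add atoms: bromine, BrBr
Why: Bromine addition to an enol ether followed by amine-mediated dehydrobromination through the α-bromo ether is the usual preparation of (Z)-1-bromo-2-ethoxyethene and is applied here to its methyl homologue; both isomers of 7 converge on 8, and the isomer with Br cis to OEt is expected to predominate and is taken by distillation.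

**Step 4**
Reactants: 9 (Z)-2-bromo-1-ethoxyprop-1-ene; 6 3-henicosyl-4-(propan-2-yloxy)cyclobut-3-ene-1,2-dione
Product: 11 4-[(Z)-1-ethoxyprop-1-en-2-yl]-2-henicosyl-4-hydroxy-3-(propan-2-yloxy)cyclobut-2-en-1-one (racemic), via vinyllithium 10 (not isolated)
Conditions: 9, t-BuLi (2 equiv), Et2O, −78 °C; then 6 in THF, −78 °C; NH4Cl aq, 0 °C; crude product kept free of acid
Reagents that add atoms: none
Why: Bromine–lithium exchange with retention gives a vinyllithium whose lithium is cis to the ethoxy oxygen, so anti β-elimination of lithium ethoxide is blocked at −78 °C, and it should add 1,2 to the more electrophilic carbonyl of 6 (the one next to the isopropoxy-bearing carbon, the other being a vinylogous ester), as is general for 3-alkoxy-4-alkylcyclobutenediones; the new carbinol stereocentre forms racemic and is erased in step 5.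

**Step 5**
Reactants: 11 4-[(Z)-1-ethoxyprop-1-en-2-yl]-2-henicosyl-4-hydroxy-3-(propan-2-yloxy)cyclobut-2-en-1-one
Product: 15 2-ethoxy-6-henicosyl-3-methyl-5-(propan-2-yloxy)cyclohexa-2,5-diene-1,4-dione, via dienylketene 12 (not isolated), via cyclohexadienone 13 (not isolated), via hydroquinone 14 (not isolated)
Conditions: toluene, 110 °C, Ar; then Ag2O, rt
Reagents that add atoms: none
Why: Heating cleaves the C(=O)–C(OH) bond of the cyclobutenone by conrotatory 4π electrocyclic ring opening to dienylketene 12, a thermal disrotatory 6π electrocyclisation then joins the ketene carbon to the ethoxy-bearing alkene carbon to give 13, enolisation aromatises to hydroquinone 14, and Ag2O oxidises 14 to quinone 15. The closest known reaction type is the Moore–Liebeskind ring expansion of 4-alkenyl- and 4-aryl-4-hydroxycyclobutenones to hydroquinones and quinones. The six-membered carbocycle closes by 6π electrocyclisation of the (Z)-dienylketene, four of its carbons coming from the four-membered ring and two from the enol ether double bond. No stereocentre results, because the carbinol centre of 11 and the sp3 centre of 13 both become sp2 and the alkene geometry of 11 is lost on aromatisation. The step needs torquoselective ring opening, which the 4-hydroxyl donor secures by rotating outward so that the alkenyl group lies cis to the ketene, and it needs one regiochemistry, which the connectivity set in steps 2 and 4 fixes (alkyl groups para, each carbonyl flanked by one alkyl-bearing and one alkoxy-bearing carbon). Enolisation of 13 should outrun loss of ethanol because it restores aromaticity by a simple proton shift.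

**Step 6**
Reactants: 15 2-ethoxy-6-henicosyl-3-methyl-5-(propan-2-yloxy)cyclohexa-2,5-diene-1,4-dione
Product: 16 3-henicosyl-2,5-dihydroxy-6-methylcyclohexa-2,5-diene-1,4-dione
Conditions: NaOH (2 M aq), EtOH–THF, 60 °C, Ar; then HCl aq
Reagents that add atoms: sodium hydroxide, [Na+].[OH-] (hydroxide oxygen replaces each alkoxy oxygen)
Why: Saponification of the two vinylogous esters by hydroxide addition–elimination at the alkoxy-bearing ring carbons, as used for 2,5-dialkoxy-3,6-dialkylbenzoquinones of the embelin class; the dianion formed is a doubly vinylogous carboxylate that should resist further attack, and acidification should release 16.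

**Compound list**
1 | docosanoic acid (behenic acid) | CCCCCCCCCCCCCCCCCCCCCC(=O)O | starting material
2 | 1-bromohenicosane | CCCCCCCCCCCCCCCCCCCCCBr | intermediate
3 | 3,4-di(propan-2-yloxy)cyclobut-3-ene-1,2-dione (diisopropyl squarate) | CC(C)OC1=C(OC(C)C)C(=O)C1=O | starting material
4 | henicosylmagnesium bromide | CCCCCCCCCCCCCCCCCCCCC[Mg]Br | intermediate
5 | 4-henicosyl-4-hydroxy-2,3-di(propan-2-yloxy)cyclobut-2-en-1-one (racemic) | O=C1C(OC(C)C)=C(OC(C)C)C1(O)CCCCCCCCCCCCCCCCCCCCC | intermediate
6 | 3-henicosyl-4-(propan-2-yloxy)cyclobut-3-ene-1,2-dione | O=C1C(=O)C(OC(C)C)=C1CCCCCCCCCCCCCCCCCCCCC | intermediate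
7 | 1-ethoxyprop-1-ene (ethyl prop-1-enyl ether, cis/trans mixture) | CC=COCC | starting material
8 | 1,2-dibromo-1-ethoxypropane (diastereomer mixture) | CC(Br)C(Br)OCC | intermediate
9 | (Z)-2-bromo-1-ethoxyprop-1-ene (Br cis to OEt) | C/C(Br)=C/OCC | intermediate
10 | (E)-(1-ethoxyprop-1-en-2-yl)lithium (Li cis to OEt) | C/C([Li])=C/OCC | intermediate
11 | 4-[(Z)-1-ethoxyprop-1-en-2-yl]-2-henicosyl-4-hydroxy-3-(propan-2-yloxy)cyclobut-2-en-1-one (racemic) | CCO/C=C(/C)C1(O)C(OC(C)C)=C(CCCCCCCCCCCCCCCCCCCCC)C1=O | intermediate
12 | (3Z,5Z)-6-ethoxy-2-henicosyl-4-hydroxy-5-methyl-3-(propan-2-yloxy)hexa-1,3,5-trien-1-one (dienylketene) | CCO/C=C(/C)C(/O)=C(/OC(C)C)C(CCCCCCCCCCCCCCCCCCCCC)=C=O | intermediate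
13 | 6-ethoxy-2-henicosyl-4-hydroxy-5-methyl-3-(propan-2-yloxy)cyclohexa-2,4-dien-1-one (racemic) | O=C1C(CCCCCCCCCCCCCCCCCCCCC)=C(OC(C)C)C(O)=C(C)C1OCC | intermediate
14 | 2-ethoxy-6-henicosyl-3-methyl-5-(propan-2-yloxy)benzene-1,4-diol | CCOc1c(C)c(O)c(OC(C)C)c(CCCCCCCCCCCCCCCCCCCCC)c1O | intermediate
15 | 2-ethoxy-6-henicosyl-3-methyl-5-(propan-2-yloxy)cyclohexa-2,5-diene-1,4-dione | CCOC1=C(C)C(=O)C(OC(C)C)=C(CCCCCCCCCCCCCCCCCCCCC)C1=O | intermediate
16 | 3-henicosyl-2,5-dihydroxy-6-methylcyclohexa-2,5-diene-1,4-dione | CCCCCCCCCCCCCCCCCCCCCC1=C(O)C(=O)C(C)=C(O)C1=O | target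

**Step count and risks**
Total step count: 6. Longest linear sequence: 5 steps (steps 1, 2, 4, 5, 6); step 3 is a one-step side branch.

Steps most likely to fail:

1. Step 4. Any vinyllithium with lithium trans to ethoxy (from residual E-bromide or from warming) can lose lithium ethoxide, and the propynyllithium so formed would compete in the addition. Attack at the vinylogous-ester carbonyl, over-addition, or acid-promoted hydrolysis of the enol ether during work-up are further ways to lose material. The fallback sets out from 6 and comes back to the route at 16. It replaces the oxygenated vinyl unit by a plain one and adds the last oxygen afterwards. Commercial isopropenylmagnesium bromide is added to 6 (THF, −78 °C) to give 2-henicosyl-4-hydroxy-3-(propan-2-yloxy)-4-(prop-1-en-2-yl)cyclobut-2-en-1-one F1. Heating in toluene as in step 5 should give 2-henicosyl-5-methyl-3-(propan-2-yloxy)benzene-1,4-diol F2, which Ag2O oxidises to 2-henicosyl-5-methyl-3-(propan-2-yloxy)cyclohexa-2,5-diene-1,4-dione F3. Nucleophilic epoxidation of its only CH-bearing double bond (H2O2, Na2CO3, aqueous dioxane) gives 4-henicosyl-1-methyl-3-(propan-2-yloxy)-7-oxabicyclo[4.1.0]hept-3-ene-2,5-dione F4. Conc. H2SO4 opens the epoxide with enolisation, as in the classical conversion of a 2-methylquinone epoxide to a 2-hydroxy-3-methylquinone, to give 2-henicosyl-6-hydroxy-5-methyl-3-(propan-2-yloxy)cyclohexa-2,5-diene-1,4-dione F5. The conditions of step 6 then cleave the isopropyl ether and give 16.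

2. Step 3. Poor control of double-bond geometry in the dehydrobromination, and loss of the volatile, hydrolytically labile bromo enol ether on distillation, would leave too little pure Z isomer. The fallback sets out from 9 in whatever isomer ratio is obtained and comes back at 10. NaNH2 in liquid NH3 eliminates HBr to give 1-ethoxyprop-1-yne F6. Radical hydrostannation (Bu3SnH, AIBN, 80 °C), which adds anti to ethoxyacetylene itself, should give tributyl[(Z)-1-ethoxyprop-1-en-2-yl]stannane F7 with tin cis to ethoxy. Tin–lithium exchange (n-BuLi, THF, −78 °C) then gives 10 for step 4.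

3. Step 5. The dienylketene may be intercepted by the neighbouring hydroxyl after ring opening with the wrong sense of rotation, the acid-labile enol ether and tertiary allylic alcohol may decompose before the ring opens, or the cyclohexadienone may lose ethanol in place of enolising. The fallback sets out from 2 and comes back at 16. It builds the substitution pattern on a preformed arene by directed metalation. Commercial 1,2,4,5-tetramethoxybenzene is lithiated (n-BuLi, TMEDA, THF, 0 °C) and methylated with MeI to give 1,2,4,5-tetramethoxy-3-methylbenzene F8. A second lithiation at the one remaining ring position and alkylation with 2 gives 1-henicosyl-2,3,5,6-tetramethoxy-4-methylbenzene F9. Oxidative demethylation with (NH4)2Ce(NO3)6 in MeCN–H2O gives 2-henicosyl-3,6-dimethoxy-5-methylcyclohexa-2,5-diene-1,4-dione F10. The conditions of step 6 hydrolyse F10 to 16.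

**Further compounds**
F1 | step 4 | 2-henicosyl-4-hydroxy-3-(propan-2-yloxy)-4-(prop-1-en-2-yl)cyclobut-2-en-1-one (racemic) | CC(=C)C1(O)C(OC(C)C)=C(CCCCCCCCCCCCCCCCCCCCC)C1=O
F2 | step 4 | 2-henicosyl-5-methyl-3-(propan-2-yloxy)benzene-1,4-diol | Cc1cc(O)c(CCCCCCCCCCCCCCCCCCCCC)c(OC(C)C)c1O
F3 | step 4 | 2-henicosyl-5-methyl-3-(propan-2-yloxy)cyclohexa-2,5-diene-1,4-dione | CC1=CC(=O)C(CCCCCCCCCCCCCCCCCCCCC)=C(OC(C)C)C1=O
F4 | step 4 | 4-henicosyl-1-methyl-3-(propan-2-yloxy)-7-oxabicyclo[4.1.0]hept-3-ene-2,5-dione (racemic) | CC12OC1C(=O)C(CCCCCCCCCCCCCCCCCCCCC)=C(OC(C)C)C2=O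
F5 | step 4 | 2-henicosyl-6-hydroxy-5-methyl-3-(propan-2-yloxy)cyclohexa-2,5-diene-1,4-dione | CC1=C(O)C(=O)C(CCCCCCCCCCCCCCCCCCCCC)=C(OC(C)C)C1=O
F6 | step 3 | 1-ethoxyprop-1-yne | CC#COCC
F7 | step 3 | tributyl[(Z)-1-ethoxyprop-1-en-2-yl]stannane | CCO/C=C(/C)[Sn](CCCC)(CCCC)CCCC
F8 | step 5 | 1,2,4,5-tetramethoxy-3-methylbenzene | COc1cc(OC)c(OC)c(C)c1OC
F9 | step 5 | 1-henicosyl-2,3,5,6-tetramethoxy-4-methylbenzene | COc1c(C)c(OC)c(OC)c(CCCCCCCCCCCCCCCCCCCCC)c1OC
F10 | step 5 | 2-henicosyl-3,6-dimethoxy-5-methylcyclohexa-2,5-diene-1,4-dione | COC1=C(C)C(=O)C(OC)=C(CCCCCCCCCCCCCCCCCCCCC)C1=O
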